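**Retrosynthetic overview**

- The target is a cycloundecadiene, numbered C1 (ring carbon carrying the exocyclic =CH2), C2, C3, C4=C5 (C5 carries CO2H), C6, C7 (isovalerate), C8, C9 (gem-dimethyl), C10, C11 (carbinol). The last step is fluoride release of a C11 silyl ether and a C5 2-(trimethylsilyl)ethyl ester.
- The only ring is closed at C1–C2 by nickel-electrocatalytic decarboxylative alkenylation. The strategy rests on C1 being a 1,1-disubstituted alkene carbon with no geometry, bonded to the plain C2 methylene, so a C2 acid (as N-acyloxyphthalimide) and a C1 alkenyl bromide can be joined with C4=C5, C7 and C11 already in place.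
- Seco chain: C4=C5 by cross-metathesis of a C5 2-substituted acrylate with pent-4-enoic acid; C6–C7 and the C7 centre by catalytic asymmetric 2-(alkoxycarbonyl)allylation of a C7 aldehyde, then isovalerylation.
- C11 is set by asymmetric transfer hydrogenation of a C11 alkynyl ketone and C1–Br comes from bromoboration of the derived alkyne. The C7–C11 backbone is 3,3-dimethylglutaric anhydride, differentiated by methanolysis.

Key step: step 13

Remark: in step 9 the ligand antipode is defined by the required Re-face addition to the C7 formyl group (giving 7S); this sense is to be confirmed by Mosher ester analysis of the allylation product before scale-up.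

**Step 1**
Reactants: 1 3,3-dimethylglutaric anhydride
Product: 2 5-methoxy-3,3-dimethyl-5-oxopentanoic acid
Conditions: MeOH, reflux
Reagents that add atoms: methanol, CO
Why: Alcoholysis of the symmetric cyclic anhydride differentiates the two termini in one operation (ester carbon becomes C7, acid carbon becomes C11).

**Step 2**
Reactants: 2 5-methoxy-3,3-dimethyl-5-oxopentanoic acid, 3 ethynyltrimethylsilane
Product: 5 methyl 3,3-dimethyl-5-oxo-7-(trimethylsilyl)hept-6-ynoate, via acid chloride 4 (not isolated)
Conditions: (COCl)2, cat. DMF, CH2Cl2, 0 °C to rt, concentrate; then 3, PdCl2(PPh3)2 (2 mol %), CuI (4 mol %), Et3N (1.1 equiv), THF, rt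
Reagents that add atoms: oxalyl chloride, O=C(Cl)C(=O)Cl (chlorine of 4 only)
Why: Acyl Sonogashira coupling of the acid chloride with the terminal alkyne forms the C11–C1 bond as an alkynyl ketone and leaves the methyl ester untouched.

**Step 3**
Reactants: 5 methyl 3,3-dimethyl-5-oxo-7-(trimethylsilyl)hept-6-ynoate
Product: 6 methyl (5S)-5-hydroxy-3,3-dimethyl-7-(trimethylsilyl)hept-6-ynoate
Conditions: Ru[(S,S)-TsNCH(Ph)CH(Ph)NH](p-cymene) (1 mol %), iPrOH, rt; crude used directly
Reagents that add atoms: none
Why: Noyori asymmetric transfer hydrogenation of an alkynyl ketone, in which the (S,S)-catalyst recognises the alkyne as the π-substituent and is expected to deliver hydride to give the (S)-propargylic alcohol (C11), under base-free conditions that spare the ester and limit δ-lactonisation.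

**Step 4**
Reactants: 6 methyl (5S)-5-hydroxy-3,3-dimethyl-7-(trimethylsilyl)hept-6-ynoate
Product: 7 methyl (5S)-5-[(tert-butyldimethylsilyl)oxy]-3,3-dimethyl-7-(trimethylsilyl)hept-6-ynoate
Conditions: TBSOTf, 2,6-lutidine, CH2Cl2, –78 to 0 °C
Reagents that add atoms: tert-butyldimethylsilyl trifluoromethanesulfonate, CC(C)(C)[Si](C)(C)OS(=O)(=O)C(F)(F)F
Why: Fast low-temperature silyl ether formation traps the δ-hydroxy ester before the Thorpe–Ingold-assisted lactonisation can compete.

**Step 5**
Reactants: 7 methyl (5S)-5-[(tert-butyldimethylsilyl)oxy]-3,3-dimethyl-7-(trimethylsilyl)hept-6-ynoate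
Product: 8 methyl (5S)-5-[(tert-butyldimethylsilyl)oxy]-3,3-dimethylhept-6-ynoate
Conditions: K2CO3 (0.3 equiv), MeOH, rt
Reagents that add atoms: none
Why: Methanolytic protodesilylation of the alkynylsilane, in which the methyl ester can only exchange with methanol and the secondary silyl ether is stable.

**Step 6**
Reactants: 8 methyl (5S)-5-[(tert-butyldimethylsilyl)oxy]-3,3-dimethylhept-6-ynoate
Product: 10 methyl (5S)-6-bromo-5-[(tert-butyldimethylsilyl)oxy]-3,3-dimethylhept-6-enoate, via alkenylborane 9 (not isolated)
Conditions: B-bromo-9-BBN (2.2 equiv), CH2Cl2, 0 °C; then AcOH, 0 °C to rt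
Reagents that add atoms: B-bromo-9-borabicyclo[3.3.1]nonane, BrB1C2CCCC1CCC2
Why: Syn bromoboration of the terminal alkyne places boron on the terminal and bromine on the internal carbon, and protodeboronation with acetic acid leaves the 2-bromo-1-alkene (C1–Br).

**Step 7**
Reactants: 10 methyl (5S)-6-bromo-5-[(tert-butyldimethylsilyl)oxy]-3,3-dimethylhept-6-enoate
Product: 11 (5S)-6-bromo-5-[(tert-butyldimethylsilyl)oxy]-3,3-dimethylhept-6-enal
Conditions: iBu2AlH (1.1 equiv), CH2Cl2, –78 °C; aq. potassium sodium tartrate work-up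
Reagents that add atoms: none
Why: Partial ester reduction through the low-temperature-stable aluminium hemiacetal gives the C7 aldehyde without touching the bromoalkene or the silyl ether.

**Step 8**
Reactants: 12 2-(bromomethyl)acrylic acid
Product: 13 2-(trimethylsilyl)ethyl 2-(bromomethyl)prop-2-enoate
Conditions: 2-(trimethylsilyl)ethanol, DCC, DMAP (5 mol %), CH2Cl2, 0 °C to rt
Reagents that add atoms: 2-(trimethylsilyl)ethanol, C[Si](C)(C)CCO
Why: Steglich esterification, with only catalytic DMAP at low temperature to limit its attack on the allylic bromide.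

**Step 9**
Reactants: 11 (5S)-6-bromo-5-[(tert-butyldimethylsilyl)oxy]-3,3-dimethylhept-6-enal, 13 2-(trimethylsilyl)ethyl 2-(bromomethyl)prop-2-enoate
Product: 15 2-(trimethylsilyl)ethyl (4S,8S)-9-bromo-8-[(tert-butyldimethylsilyl)oxy]-4-hydroxy-6,6-dimethyl-2-methylidenedec-9-enoate, via trimethylsilyl ether 14 (not isolated)
Conditions: CrCl2 (10 mol %), tridentate 1,8-bis(oxazolinyl)carbazole ligand (12 mol %, antipode giving Re-face attack), Mn powder (2 equiv), Me3SiCl (2 equiv), iPr2NEt (0.3 equiv), THF, rt; then 10 % aq. citric acid, THF, 0 °C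
Reagents that add atoms: chlorotrimethylsilane, C[Si](C)(C)Cl (silyl group of 14 only)
Why: Catalytic asymmetric Nozaki–Hiyama-type 2-(alkoxycarbonyl)allylation, in which the allylchromium species formed from 13 and divalent chromium (recycled by Mn and Me3SiCl) adds to the Re face of the aldehyde inside the chiral ligand sphere and so sets C7 as (S) independently of the remote C11 centre, while the cold, mildly acidic release of the alcohol is meant to avoid lactonisation onto the ester.

**Step 10**
Reactants: 15 2-(trimethylsilyl)ethyl (4S,8S)-9-bromo-8-[(tert-butyldimethylsilyl)oxy]-4-hydroxy-6,6-dimethyl-2-methylidenedec-9-enoate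
Product: 16 2-(trimethylsilyl)ethyl (4S,8S)-9-bromo-8-[(tert-butyldimethylsilyl)oxy]-6,6-dimethyl-2-methylidene-4-[(3-methylbutanoyl)oxy]dec-9-enoate
Conditions: (Me2CHCH2CO)2O, Et3N, DMAP (10 mol %), CH2Cl2, 0 °C
Reagents that add atoms: 3-methylbutanoic anhydride, CC(C)CC(=O)OC(=O)CC(C)C
Why: DMAP-catalysed acylation of the secondary alcohol installs the C7 isovalerate and removes the hydroxyl that could otherwise lactonise onto the C5 ester.

**Step 11**
Reactants: 16 2-(trimethylsilyl)ethyl (4S,8S)-9-bromo-8-[(tert-butyldimethylsilyl)oxy]-6,6-dimethyl-2-methylidene-4-[(3-methylbutanoyl)oxy]dec-9-enoate, 17 pent-4-enoic acid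
Product: 18 (4E,7S,11S)-12-bromo-11-[(tert-butyldimethylsilyl)oxy]-9,9-dimethyl-7-[(3-methylbutanoyl)oxy]-5-{[2-(trimethylsilyl)ethoxy]carbonyl}trideca-4,12-dienoic acid
Conditions: second-generation Hoveyda–Grubbs catalyst RuCl2(H2IMes)(=CH-C6H4-2-OiPr) (2 × 5 mol %), 17 (5 equiv), CH2Cl2, 40 °C
Reagents that add atoms: none
Why: Olefin cross-metathesis of a 1,1-disubstituted acrylate with a terminal alkene should give the trisubstituted enoate as the thermodynamically preferred (E)-isomer (C3 trans to the ester), with the hindered, electron-poor C1 bromoalkene and the free acid as spectators.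

**Step 12**
Reactants: 18 (4E,7S,11S)-12-bromo-11-[(tert-butyldimethylsilyl)oxy]-9,9-dimethyl-7-[(3-methylbutanoyl)oxy]-5-{[2-(trimethylsilyl)ethoxy]carbonyl}trideca-4,12-dienoic acid
Product: 19 1,3-dioxoisoindolin-2-yl (4E,7S,11S)-12-bromo-11-[(tert-butyldimethylsilyl)oxy]-9,9-dimethyl-7-[(3-methylbutanoyl)oxy]-5-{[2-(trimethylsilyl)ethoxy]carbonyl}trideca-4,12-dienoate
Conditions: N-hydroxyphthalimide, DIC, DMAP (10 mol %), CH2Cl2, rt
Reagents that add atoms: N-hydroxyphthalimide, O=C1c2ccccc2C(=O)N1O
Why: Carbodiimide coupling converts the C2 acid into the redox-active N-acyloxyphthalimide under neutral conditions that leave all other esters alone.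

**Step 13**
Reactants: 19 1,3-dioxoisoindolin-2-yl (4E,7S,11S)-12-bromo-11-[(tert-butyldimethylsilyl)oxy]-9,9-dimethyl-7-[(3-methylbutanoyl)oxy]-5-{[2-(trimethylsilyl)ethoxy]carbonyl}trideca-4,12-dienoate
Product: 20 2-(trimethylsilyl)ethyl (4E,7S,11S)-11-[(tert-butyldimethylsilyl)oxy]-9,9-dimethyl-1-methylidene-7-[(3-methylbutanoyl)oxy]cycloundec-4-ene-5-carboxylate (ring numbering of the overview)
Conditions: NiCl2·6H2O (20 mol %), 2,2′-bipyridine (24 mol %), AgNO3 (0.3 equiv), LiCl, DMF, Mg anode, reticulated vitreous carbon cathode, constant low current, rt; 19 added by syringe pump over 10 h (stationary concentration below 2 mM)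
Reagents that add atoms: none
Why: Proposed new method: cathodically generated low-valent nickel–bipyridine inserts into the C1–Br bond to give an alkenylnickel bromide, while single-electron reduction of the N-acyloxyphthalimide (at the silver-coated cathode or by monovalent nickel) expels phthalimide anion and CO2 and leaves the primary C2 radical, whose capture by the tethered alkenylnickel gives a trivalent alkyl(alkenyl)nickel species that reductively eliminates the C1–C2 bond. The closest known reaction type is the intermolecular nickel-electrocatalytic decarboxylative alkenylation of redox-active esters with alkenyl bromides, which has not been used as a ring closure. The eleven-membered carbocycle, the only ring, closes by intramolecular radical capture through a twelve-membered nickelacycle followed by C(sp3)–C(sp2) reductive elimination. No stereocentre is formed and none is at risk, because C7 and C11 never become radical or organometallic sites, the 1,1-disubstituted C1 bromoalkene has no geometry to lose and the C4=C5 enoate is not involved. The step needs ring closure to outrun hydrogen abstraction or over-reduction of the C2 radical, intermolecular coupling and radical addition to an acrylate, and for this it relies on slow addition to a low stationary concentration, the fast capture of an unstabilised primary radical by nickel, the hindered trisubstituted acrylate and the turn elements of the chain (C9 gem-dimethyl, C3 and C6 cis on C4=C5). The isovalerate, the 2-(trimethylsilyl)ethyl ester and the silyl ether should be inert to this near-neutral reductive electrolysis.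

**Step 14**
Reactants: 20 2-(trimethylsilyl)ethyl (4E,7S,11S)-11-[(tert-butyldimethylsilyl)oxy]-9,9-dimethyl-1-methylidene-7-[(3-methylbutanoyl)oxy]cycloundec-4-ene-5-carboxylate
Product: 21 (4E,7S,11S)-11-hydroxy-9,9-dimethyl-1-methylidene-7-[(3-methylbutanoyl)oxy]cycloundec-4-ene-5-carboxylic acid (CNP0400752.1; ring numbering of the overview)
Conditions: TBAF (5 equiv), THF, 0 °C to rt; then dilute aq. HCl to pH 4
Reagents that add atoms: none
Why: Fluoride-mediated desilylation cleaves the C11 silyl ether and fragments the 2-(trimethylsilyl)ethyl ester (loss of ethene and Me3SiF) to the carboxylate in one operation, leaving the isovalerate and both alkenes untouched.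

**Compound list**

1 | 3,3-dimethylglutaric anhydride | CC1(C)CC(=O)OC(=O)C1 | starting material
2 | 5-methoxy-3,3-dimethyl-5-oxopentanoic acid | COC(=O)CC(C)(C)CC(=O)O | intermediate
3 | ethynyltrimethylsilane | C#C[Si](C)(C)C | starting material
4 | methyl 5-chloro-3,3-dimethyl-5-oxopentanoate (acid chloride, not isolated) | COC(=O)CC(C)(C)CC(=O)Cl | intermediate
5 | methyl 3,3-dimethyl-5-oxo-7-(trimethylsilyl)hept-6-ynoate | COC(=O)CC(C)(C)CC(=O)C#C[Si](C)(C)C | intermediate
6 | methyl (5S)-5-hydroxy-3,3-dimethyl-7-(trimethylsilyl)hept-6-ynoate | COC(=O)CC(C)(C)C[C@H](O)C#C[Si](C)(C)C | intermediate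
7 | methyl (5S)-5-[(tert-butyldimethylsilyl)oxy]-3,3-dimethyl-7-(trimethylsilyl)hept-6-ynoate | COC(=O)CC(C)(C)C[C@H](O[Si](C)(C)C(C)(C)C)C#C[Si](C)(C)C | intermediate
8 | methyl (5S)-5-[(tert-butyldimethylsilyl)oxy]-3,3-dimethylhept-6-ynoate | COC(=O)CC(C)(C)C[C@H](O[Si](C)(C)C(C)(C)C)C#C | intermediate
9 | methyl (5S,6Z)-7-(9-borabicyclo[3.3.1]nonan-9-yl)-6-bromo-5-[(tert-butyldimethylsilyl)oxy]-3,3-dimethylhept-6-enoate (alkenylborane, not isolated) | COC(=O)CC(C)(C)C[C@H](O[Si](C)(C)C(C)(C)C)/C(Br)=C/B1C2CCCC1CCC2 | intermediate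
10 | methyl (5S)-6-bromo-5-[(tert-butyldimethylsilyl)oxy]-3,3-dimethylhept-6-enoate | COC(=O)CC(C)(C)C[C@H](O[Si](C)(C)C(C)(C)C)C(Br)=C | intermediate
11 | (5S)-6-bromo-5-[(tert-butyldimethylsilyl)oxy]-3,3-dimethylhept-6-enal | O=CCC(C)(C)C[C@H](O[Si](C)(C)C(C)(C)C)C(Br)=C | intermediate
12 | 2-(bromomethyl)acrylic acid | C=C(CBr)C(=O)O | starting material
13 | 2-(trimethylsilyl)ethyl 2-(bromomethyl)prop-2-enoate | C=C(CBr)C(=O)OCC[Si](C)(C)C | intermediate
14 | 2-(trimethylsilyl)ethyl (4S,8S)-9-bromo-8-[(tert-butyldimethylsilyl)oxy]-6,6-dimethyl-2-methylidene-4-[(trimethylsilyl)oxy]dec-9-enoate (trimethylsilyl ether, not isolated) | C=C(C[C@@H](O[Si](C)(C)C)CC(C)(C)C[C@H](O[Si](C)(C)C(C)(C)C)C(Br)=C)C(=O)OCC[Si](C)(C)C | intermediate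
15 | 2-(trimethylsilyl)ethyl (4S,8S)-9-bromo-8-[(tert-butyldimethylsilyl)oxy]-4-hydroxy-6,6-dimethyl-2-methylidenedec-9-enoate | C=C(C[C@@H](O)CC(C)(C)C[C@H](O[Si](C)(C)C(C)(C)C)C(Br)=C)C(=O)OCC[Si](C)(C)C | intermediate
16 | 2-(trimethylsilyl)ethyl (4S,8S)-9-bromo-8-[(tert-butyldimethylsilyl)oxy]-6,6-dimethyl-2-methylidene-4-[(3-methylbutanoyl)oxy]dec-9-enoate | C=C(C[C@@H](OC(=O)CC(C)C)CC(C)(C)C[C@H](O[Si](C)(C)C(C)(C)C)C(Br)=C)C(=O)OCC[Si](C)(C)C | intermediate
17 | pent-4-enoic acid | C=CCCC(=O)O | starting material
18 | (4E,7S,11S)-12-bromo-11-[(tert-butyldimethylsilyl)oxy]-9,9-dimethyl-7-[(3-methylbutanoyl)oxy]-5-{[2-(trimethylsilyl)ethoxy]carbonyl}trideca-4,12-dienoic acid | O=C(O)CC/C=C(/C(=O)OCC[Si](C)(C)C)C[C@@H](OC(=O)CC(C)C)CC(C)(C)C[C@H](O[Si](C)(C)C(C)(C)C)C(Br)=C | intermediate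
19 | 1,3-dioxoisoindolin-2-yl ester of 18 (seco N-acyloxyphthalimide, key-step precursor) | O=C(CC/C=C(/C(=O)OCC[Si](C)(C)C)C[C@@H](OC(=O)CC(C)C)CC(C)(C)C[C@H](O[Si](C)(C)C(C)(C)C)C(Br)=C)ON1C(=O)c2ccccc2C1=O | intermediate
20 | 2-(trimethylsilyl)ethyl (4E,7S,11S)-11-[(tert-butyldimethylsilyl)oxy]-9,9-dimethyl-1-methylidene-7-[(3-methylbutanoyl)oxy]cycloundec-4-ene-5-carboxylate (protected macrocycle) | C=C1CC/C=C(/C(=O)OCC[Si](C)(C)C)C[C@@H](OC(=O)CC(C)C)CC(C)(C)C[C@@H]1O[Si](C)(C)C(C)(C)C | intermediate
21 | (4E,7S,11S)-11-hydroxy-9,9-dimethyl-1-methylidene-7-[(3-methylbutanoyl)oxy]cycloundec-4-ene-5-carboxylic acid (CNP0400752.1) | C=C1CC/C=C(/C(=O)O)C[C@@H](OC(=O)CC(C)C)CC(C)(C)C[C@@H]1O | target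

**Step count**

Total: 14 steps. Longest linear sequence: 13 steps (steps 1–7 and 9–14); step 8 prepares the allylating reagent.

**Steps most likely to fail**

1. Step 13 (proposed new method).
   - What may go wrong: capture of the C2 radical by the tethered alkenylnickel may be slower than hydrogen abstraction or cathodic reduction of the radical, giving the C2–H seco compound.
   - Coupling between molecules may give dimers and oligomers.
   - The homoallylic C2 radical can close reversibly onto C4 to a tertiary, ester-stabilised cyclopropylcarbinyl radical that is reduced instead of coupled.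
   - The C1–Br bond may be reduced to C1–H.
   - Fallback (known chemistry, sets out from 19, returns at 20): 19 would undergo the light-driven decarboxylative borylation with bis(catecholato)diboron in N,N-dimethylacetamide (blue LEDs), giving the C2 catechol boronate F1. This would be transesterified in the same flask with pinacol and Et3N to the primary alkyl pinacol boronate F2. F2 would then be closed at C1–C2 by an intramolecular B-alkyl Suzuki–Miyaura coupling with the C1 bromoalkene (PdCl2(dppf), Ag2O, K2CO3, THF, 70 °C, below 2 mM) to give 20. This replaces the radical ring closure by a two-electron transmetalation and reductive elimination.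

2. Step 11.
   - What may go wrong: the 2-substituted acrylate may turn over slowly, so that self-metathesis of pent-4-enoic acid and catalyst decay dominate.
   - The ruthenium carbene may be deactivated by the bromoalkene.
   - Double-bond migration may erode the enoate.
   - Fallback (sets out from 16, returns at 20): the order of the two bond formations is exchanged. Pent-4-enoic acid 17 would be converted (N-hydroxyphthalimide, DIC, CH2Cl2) into 1,3-dioxoisoindolin-2-yl pent-4-enoate F3. 16 and F3 would be joined at C1–C2 by the established intermolecular nickel-electrocatalytic decarboxylative alkenylation (NiCl2·6H2O, 2,2′-bipyridine, AgNO3, DMF, Mg anode) to give triene F4. Ring-closing metathesis of F4 between the terminal vinyl group and the acrylate (second-generation Hoveyda–Grubbs catalyst, dilute toluene, 80 °C) would then form C4=C5 inside the ring and give 20. The hindered trisubstituted alkene is then made intramolecularly, the ring-cis arrangement of C3 and C6 being the required (E)-enoate; steps 12 and 13 are not needed in this variant.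

3. Step 9.
   - What may go wrong: facial selectivity may be poor with the β-quaternary aldehyde, or the sense of induction may be opposite to the one assumed.
   - The γ-hydroxy ester may lactonise to the α-methylene-γ-butyrolactone during silyl ether cleavage.
   - The allylic bromide may undergo reductive homocoupling.
   - Fallback (sets out from 11, returns at 16): the C7 centre would be set by organocatalytic propargylboration and the acrylate made afterwards by carbonylation. 11 would react with allenylboronic acid pinacol ester under catalysis by (R)-3,3′-bis(2,4,6-triisopropylphenyl)-1,1′-binaphthyl-2,2′-diyl hydrogen phosphate (toluene, 4 Å sieves, –20 °C; Re-face addition expected) to give the O-boryl adduct F5, hydrolysed on work-up to the (7S)-homopropargylic alcohol F6. Acylation with 3-methylbutanoic anhydride (Et3N, DMAP) would give the isovalerate alkyne F7. Markovnikov hydroalkoxycarbonylation of the terminal alkyne of F7 (Pd(OAc)2, 2-pyridyldiphenylphosphine, MsOH, CO, 2-(trimethylsilyl)ethanol, 45 °C) would give 16. The cationic palladium hydride cycle is expected to leave the C1–Br bond alone at this temperature, and no free γ-hydroxy ester occurs on this path.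

**Further compounds**

F1 | step 13 | C2 catechol boronate from 19 (not isolated) | O1c2ccccc2OB1CC/C=C(/C(=O)OCC[Si](C)(C)C)C[C@@H](OC(=O)CC(C)C)CC(C)(C)C[C@H](O[Si](C)(C)C(C)(C)C)C(Br)=C
F2 | step 13 | C2 pinacol boronate | CC1(C)OB(CC/C=C(/C(=O)OCC[Si](C)(C)C)C[C@@H](OC(=O)CC(C)C)CC(C)(C)C[C@H](O[Si](C)(C)C(C)(C)C)C(Br)=C)OC1(C)C
F3 | step 11 | 1,3-dioxoisoindolin-2-yl pent-4-enoate | C=CCCC(=O)ON1C(=O)c2ccccc2C1=O
F4 | step 11 | triene: 16 with the C1 bromine replaced by a but-3-enyl group | C=C(C[C@@H](OC(=O)CC(C)C)CC(C)(C)C[C@H](O[Si](C)(C)C(C)(C)C)C(=C)CCC=C)C(=O)OCC[Si](C)(C)C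
F5 | step 9 | O-(pinacolatoboryl) adduct of the homopropargylic alcohol (not isolated) | C#CC[C@@H](OB1OC(C)(C)C(C)(C)O1)CC(C)(C)C[C@H](O[Si](C)(C)C(C)(C)C)C(Br)=C
F6 | step 9 | (4S,8S)-9-bromo-8-[(tert-butyldimethylsilyl)oxy]-6,6-dimethyldec-9-en-1-yn-4-ol | C#CC[C@@H](O)CC(C)(C)C[C@H](O[Si](C)(C)C(C)(C)C)C(Br)=C
F7 | step 9 | (4S,8S)-9-bromo-8-[(tert-butyldimethylsilyl)oxy]-6,6-dimethyldec-9-en-1-yn-4-yl 3-methylbutanoate | C#CC[C@@H](OC(=O)CC(C)C)CC(C)(C)C[C@H](O[Si](C)(C)C(C)(C)C)C(Br)=C
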